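## Retrosynthetic overview

- (−)-Carinol ⇐ hydrogenolysis of two aryl benzyl ethers and hydride opening of a trans-3,4-bis(arylmethyl)-4-hydroxy-γ-butyrolactone.
- Key disconnection: the ArCH2–C(OH) bond at the tertiary carbinol, made by a visible-light photocatalytic C–H benzylation of a cis-3-arylmethyl-4-hydroxy-γ-butyrolactone with O-benzylvanillin tosylhydrazone. The new group enters anti to the existing arylmethyl group.
- That hydroxy-lactone ⇐ chemoselective reduction and lactonisation of the Frater–Seebach alkylation product of dimethyl (S)-malate with O-benzylvanillyl bromide. The malate carbinol centre sets the CH(CH2Ar) centre.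
- Rings: the target is acyclic. One temporary γ-lactone is formed in step 2 (to relay stereochemistry) and opened in step 5.

Assumption: 4-(benzyloxy)-3-methoxybenzyl bromide (2) is taken as a catalogue compound; if not in stock it is one step (PBr3) from commercial 4-benzyloxy-3-methoxybenzyl alcohol.

## Route

**Step 1**
Reactants: 1, dimethyl (S)-malate; 2, 4-(benzyloxy)-3-methoxybenzyl bromide
Product: 3, dimethyl (2S,3R)-3-[4-(benzyloxy)-3-methoxybenzyl]-2-hydroxybutanedioate
Conditions: LiHMDS (2.2 equiv), THF, −78 °C; then 2, −78 → −20 °C; AcOH quench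
Reagents that add atoms: 2, 4-(benzyloxy)-3-methoxybenzyl bromide, COc1cc(CBr)ccc1OCc1ccccc1
Why: Frater–Seebach alkylation; the lithium-chelated alkoxide–enolate is alkylated anti to the C1 ester, giving the (2S,3R) anti product (typically about 10:1), so the new C3 centre is set by the purchased malate centre.

**Step 2**
Reactants: 3
Product: 4, (3R,4S)-3-[4-(benzyloxy)-3-methoxybenzyl]-4-hydroxyoxolan-2-one (OH and arylmethyl cis)
Conditions: BH3·SMe2 (1.1 equiv), NaBH4 (5 mol%), THF, 0 °C → rt; MeOH quench; then TFA (cat.), CH2Cl2, rt
Reagents that add atoms: none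
Why: Hydroxyl-directed borane reduction of the α-hydroxy ester only, followed by acid lactonisation of the 3,4-dihydroxy ester; no stereocentre is touched, the minor C3 epimer is removed by crystallisation, and the carbinol C–H ends up on the face opposite the arylmethyl group.

**Step 3**
Reactants: 5, 4-(benzyloxy)-3-methoxybenzaldehyde; 6, p-toluenesulfonyl hydrazide
Product: 7, (E)-N′-[4-(benzyloxy)-3-methoxybenzylidene]-4-methylbenzenesulfonohydrazide
Conditions: MeOH, rt, 2 h; filter the crystalline product
Reagents that add atoms: 6, p-toluenesulfonyl hydrazide, Cc1ccc(cc1)S(=O)(=O)NN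
Why: Simple hydrazone condensation, driven by crystallisation.

**Step 4**
Reactants: 4; 7 (1.5 equiv)
Product: 8, (3R,4S)-3,4-bis[4-(benzyloxy)-3-methoxybenzyl]-4-hydroxyoxolan-2-one (arylmethyl groups trans; OH cis to the C3 arylmethyl)
Conditions: [Ir(dF(CF3)ppy)2(dtbbpy)]PF6 (2 mol%), quinuclidine (1.2 equiv), Bu4N·H2PO4 (25 mol%), MeCN/DMSO 4:1, 450 nm LEDs, 25 °C, degassed; then KOAc (3 equiv), 60 °C, 2 h
Reagents that add atoms: 7, O-benzylvanillin tosylhydrazone, COc1cc(/C=N/NS(=O)(=O)c2ccc(C)cc2)ccc1OCc1ccccc1 (delivers the ArCH unit; N2 and sulfinate are lost)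
Why: Proposed new method: a photoredox/HAT C–H benzylation of a free secondary alcohol in which excited Ir(III) oxidises quinuclidine to its radical cation, this abstracts the hydridic, phosphate-hydrogen-bonded C4–H of 4 (on the open face), the planar α-hydroxy radical (old C4 configuration erased) adds to the electrophilic C=N carbon of 7 anti to the C3 arylmethyl group, the hydrazinyl radical is reduced by Ir(II) and protonated, and sulfinate then N2 are lost (completed by KOAc at 60 °C, as in a tosylhydrazone reduction) to leave CH2Ar, so the new tetrasubstituted C4 centre is fixed by the malate-derived C3 centre; the closest known reactions are hydrogen-bond-assisted quinuclidine-HAT α-alkylation of alcohols with Michael acceptors and radical addition to N-sulfonylhydrazones with sulfinate/N2 extrusion (HAT alkyl–alkyl coupling, radical hydromethylation), which have not been combined on a secondary alcohol to build a tertiary carbinol stereocentre.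

**Step 5**
Reactants: 8
Product: 9, (2S,3S)-2,3-bis[4-(benzyloxy)-3-methoxybenzyl]butane-1,2,4-triol
Conditions: LiAlH4 (2.5 equiv), THF, 0 °C → rt; Rochelle salt work-up
Reagents that add atoms: none
Why: Hydride reduction of the lactone to the diol is fast at 0 °C; the aryl benzyl ethers and both stereocentres are untouched (the CIP descriptor at the CH centre changes from R to S only because the priorities change).

**Step 6**
Reactants: 9
Product: 10, (−)-carinol, (2S,3S)-2,3-bis(4-hydroxy-3-methoxybenzyl)butane-1,2,4-triol
Conditions: H2 (1 atm), 10% Pd/C, MeOH/EtOAc, rt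
Reagents that add atoms: none
Why: Hydrogenolysis of the two aryl benzyl ethers; the ArCH2–C bonds carry no benzylic heteroatom and the homobenzylic tertiary alcohol is stable.

## Compound list

1 | dimethyl (S)-malate | COC(=O)C[C@H](O)C(=O)OC | starting material
2 | 4-(benzyloxy)-3-methoxybenzyl bromide | COc1cc(CBr)ccc1OCc1ccccc1 | starting material
3 | dimethyl (2S,3R)-3-[4-(benzyloxy)-3-methoxybenzyl]-2-hydroxybutanedioate | COC(=O)[C@@H](O)[C@@H](Cc1ccc(OCc2ccccc2)c(OC)c1)C(=O)OC | intermediate
4 | (3R,4S)-3-[4-(benzyloxy)-3-methoxybenzyl]-4-hydroxyoxolan-2-one | O=C1OC[C@@H](O)[C@H]1Cc2ccc(OCc3ccccc3)c(OC)c2 | intermediate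
5 | 4-(benzyloxy)-3-methoxybenzaldehyde (O-benzylvanillin) | COc1cc(C=O)ccc1OCc1ccccc1 | starting material
6 | p-toluenesulfonyl hydrazide | Cc1ccc(cc1)S(=O)(=O)NN | starting material
7 | O-benzylvanillin (E)-N-tosylhydrazone | COc1cc(/C=N/NS(=O)(=O)c2ccc(C)cc2)ccc1OCc1ccccc1 | intermediate
8 | (3R,4S)-3,4-bis[4-(benzyloxy)-3-methoxybenzyl]-4-hydroxyoxolan-2-one | O=C1OC[C@](O)(Cc2ccc(OCc3ccccc3)c(OC)c2)[C@H]1Cc4ccc(OCc5ccccc5)c(OC)c4 | intermediate
9 | (2S,3S)-2,3-bis[4-(benzyloxy)-3-methoxybenzyl]butane-1,2,4-triol | COc1cc(C[C@@H](CO)[C@](O)(CO)Cc2ccc(OCc3ccccc3)c(OC)c2)ccc1OCc1ccccc1 | intermediate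
10 | (−)-carinol, (2S,3S)-2,3-bis(4-hydroxy-3-methoxybenzyl)butane-1,2,4-triol | COc1cc(C[C@@H](CO)[C@](O)(CO)Cc2ccc(O)c(OC)c2)ccc1O | target

## Summary

Total steps: 6. Longest linear sequence: 5 (1 → 3 → 4 → 8 → 9 → 10).

Steps most likely to fail:

1. **Step 4 (the proposed new photochemical C–H benzylation).** The risks are competing H-abstraction at ArOCH2Ph or benzylic sites, slow addition of the hindered radical to the hydrazone, and an incomplete sulfinate/N2 loss. Fallback with known chemistry (self-regeneration of stereocentres):
   - saponify 3 to the diacid;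
   - condense with pivalaldehyde (acid catalyst) to the cis-2-tert-butyl-1,3-dioxolan-4-one;
   - form the dianion with LiHMDS and alkylate with 2 anti to the tert-butyl group (overall retention at the carbinol carbon);
   - reduce with LiAlH4 to 9, then carry out step 6.

2. **Step 1 (diastereoselectivity and yield of the dianion alkylation with an electron-rich benzylic bromide).** Fallback: trans-selective dianion benzylation of commercial (R)-3-hydroxy-γ-butyrolactone with 2. This gives the (3R,4R) C4-epimer of 4 in one step. Because step 4 erases the carbinol configuration, this epimer converges on the same radical and on 8.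

3. **Step 2 (regioselective borane reduction, possible over-reduction or dehydration on lactonisation).** Fallback:
   - reduce 3 fully with LiAlH4 to the 1,2,4-triol;
   - protect the terminal 1,2-diol as the acetonide;
   - oxidise the remaining primary alcohol to the acid (TEMPO/PhI(OAc)2, aqueous MeCN);
   - treat with aqueous acid to remove the acetonide and lactonise to 4.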